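The numbers in the tables are calculated on assumed constants.

The teal flask slows as it runs, making product at 0.00510 M min⁻¹ over its first 2.0 min but at 0.00226 M min⁻¹ over its last stretch, and this bend is followed here by integrating its rate.

| flask | starting material | reagent | free catalyst | time |
|---|---|---|---|---|
| teal | 0.0800 M | 0.120 M | 0.00160 M |  |
| ochre | 0.0480 M | 0.0880 M | 0.00160 M |  |
| green | 0.0800 M | 0.180 M | 0.00160 M |  |
| blue | 0.120 M | 0.120 M | 0.00160 M |  |
| grey | 0.240 M | 0.120 M | 8.00 × 10⁻⁴ M | 14 min |

| run | time / min | [product] / M |
|---|---|---|
| teal run | 0.56 | 0.0023 |
| teal run | 1.1 | 0.0056 |
| teal run | 2.0 | 0.0102 |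
| teal run | 3.9 | 0.0189 |
| teal run | 7.4 | 0.0304 |
| teal run | 14 | 0.0453 |
| ochre run | 0.56 | 0.0021 |
| ochre run | 1.1 | 0.0026 |
| ochre run | 2.0 | 0.0044 |
| ochre run | 3.9 | 0.0103 |
| ochre run | 7.4 | 0.0166 |
| ochre run | 14 | 0.0254 |
| green run | 0.56 | 0.0044 |
| green run | 1.1 | 0.0078 |
| green run | 2.0 | 0.0138 |
| green run | 3.9 | 0.0259 |
| green run | 7.4 | 0.0414 |
| green run | 14 | 0.0588 |
| blue run | 0.56 | 0.0038 |
| blue run | 1.1 | 0.0080 |
| blue run | 2.0 | 0.0136 |
| blue run | 3.9 | 0.0255 |
| blue run | 7.4 | 0.0398 |
| blue run | 14 | 0.0587 |

(readings scatter by 6 × 10⁻⁴ M)

- Overall: starting material + reagent -> product, with free catalyst as catalyst.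
- Constant volume, constant temperature.
- What is held in complexes is read along with the free species.
- "The second partner" is reagent.
- An order is taken over about fifteen percent of the charge, up and down.

1. order of the initial rate in [reagent], near the charge of the teal run, the rate being that where two percent of its starting material are product
2. order of the initial rate in [starting material], near the charge of the teal run, the rate being that where two percent of its starting material are product (one fixed amount of product, the same in the runs compared)
3. the ochre run starts with 0.0320 M less of starting material and of reagent than the teal run, and with no product. Compared where both hold the same amount of starting material, once fifteen percent of what the ochre run was charged with has turned into product, is the ochre run faster, slower or alike (within a tenth)?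
4. product in the grey run at 14 min, as a share of the starting material charged

Take the rate as κ × [starting material] × [reagent], with κ the clock constant. With S and R as the charges and P the product at time t, integration gives:

κ·t = ln[ S·(R − P) / (R·(S − P)) ] / (R − S)

κ·t = P / (S·(S − P)) for equal charges

The last readings give 0.645 M⁻¹ min⁻¹ for teal and 0.666 M⁻¹ min⁻¹ for green. The constant therefore holds when reagent is raised, which reads as a reagent order near one.

Starting material is another matter, though ochre and blue also differ in reagent, 0.0880 M against 0.120 M, and the fall below is read as that of starting material on the strength of teal and green. The constant falls from 0.737 M⁻¹ min⁻¹ in ochre to 0.570 M⁻¹ min⁻¹ in blue. That fall reads as a charge exponent, the power at which the constant drops as the starting material charged rises, of 0.280.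

Carried to the grey charge, the exponent gives a constant of 0.469 M⁻¹ min⁻¹. Teal, ochre, green and blue share 0.00160 M of free catalyst, while the grey flask holds half of that, so this reckoning, which is the one made here, draws the curve first with the catalyst taken as having no effect.

The curve opens at 0.0135 M min⁻¹. Reagent is the limiting reagent, 0.120 M against 0.240 M of starting material, so the level is 0.120 M of product, 50.0% of the charge. Half of that level comes at 7.20 min, the knee. Solving the closed form for P at 14 min gives 0.0847 M, or 35.3%. With the constant scaled to the catalyst charge instead, it gives 0.0590 M, or 24.6%. These two figures are the ends of the range reckoned here.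

The forecast gives 0.8 (0.6 to 0.95) for the reagent order, 0.75 (0.55 to 0.92) for the starting-material order, faster for ochre, and 22% (17% to 28%) for grey, below the bracket here. Its ground for grey: “I assume the rate is first order in catalyst”.

The grey flask gives 33.6% at 14 min. Near the teal charge the orders are 1.0 in reagent and 0.75 in starting material, and where ochre and teal hold the same amount of starting material they are alike, at a rate ratio of 1.0.

    2 free catalyst ⇌ catalyst dimer, settled at all times (28300 M⁻¹)
    free catalyst + starting material + reagent → product + free catalyst (1068 M⁻² min⁻¹)
    starting material + reagent → product (0.7500 M⁻¹ min⁻¹)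
    2 starting material ⇌ idle substrate dimer, settled at all times (5.800 M⁻¹)

Through the closed form, the grey product of 0.0807 M at 14 min is a constant, averaged over that time, of 0.421 M⁻¹ min⁻¹, which is 89.8% of the value carried by the exponent 0.280. The same exponent, taken from ochre to the teal charge, puts the moment when the product made comes to half of the starting material charged in teal at 11.3 min, and the teal run reached that point at 11.3 min.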